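**Plan**

- The last retrosynthetic cut is the C2–C3 bond of the pyran ring (ring C), with the hydrogen on C4 returned to C2. This turns the O1–C2H2 unit back into a methyl ether on C8a and the target into an isomeric (E)-styrylquinone.
- The enabling feature: O1–C2 is the methoxy group on C8a, flanked by the C8 methoxy group. C3 (on the quinone, ring B) and C4 (on C4a of ring A) are the alkene carbons, so C4 is the δ-terminus of a vinylogous quinone acceptor lying 1,5 to the methyl hydrogens.
- The next cuts are the quinone–C3 bond (Suzuki–Miyaura coupling, bromoquinone plus (E)-styrylboronate) and the C3=C4 alkene (boron-Wittig olefination of a ring A benzaldehyde). The C6 oxygen is traced to bromination and borylation/oxidation of 2,3,4-trimethoxybenzaldehyde.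
- Forward: ring A is functionalised and chain-extended, joined to the preformed quinone ring, and the pyran ring is closed last by hydride shift and C–C bond formation.
- The only stereocentre, C3 (S), arises in that last C–C closure under control of a chiral Brønsted acid.

Key step: step 8

Remark: both starting materials are taken as purchasable, and since the sense of induction of the chiral acid cannot be predicted, the catalyst enantiomer that leads to 3S is to be fixed in a first screen.

**Route**

Step 1
Reactants: 1 2,3,4-trimethoxybenzaldehyde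
Product: 2 5-bromo-2,3,4-trimethoxybenzaldehyde
Conditions: NBS, DMF, rt
Reagents that add atoms: N-bromosuccinimide O=C1CCC(=O)N1Br
Why: Electrophilic aromatic bromination should go to C5, the only free position that is para to one methoxy group, ortho to another and meta to the deactivating formyl group.

Step 2
Reactants: 2 5-bromo-2,3,4-trimethoxybenzaldehyde
Product: 4 5-hydroxy-2,3,4-trimethoxybenzaldehyde, via arylboronic acid pinacol ester 3 (not isolated)
Conditions: B2pin2, PdCl2(dppf) (3 mol%), KOAc, 1,4-dioxane, 85 °C; then 30% aq H2O2, THF, 0 °C to rt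
Reagents that add atoms: bis(pinacolato)diboron CC1(C)OB(OC1(C)C)B1OC(C)(C)C(C)(C)O1 (boron unit of 3); hydrogen peroxide OO (hydroxyl oxygen of 4)
Why: Miyaura borylation of the aryl bromide followed by oxidative ipso-hydroxylation of the boronate (aryl migration from boron to oxygen) is a standard bromide-to-phenol exchange that should leave the non-enolisable aldehyde intact at low temperature.

Step 3
Reactants: 4 5-hydroxy-2,3,4-trimethoxybenzaldehyde
Product: 5 2,3,4-trimethoxy-5-[(triisopropylsilyl)oxy]benzaldehyde
Conditions: TIPSCl, imidazole, DMF, rt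
Reagents that add atoms: triisopropylsilyl chloride CC(C)[Si](Cl)(C(C)C)C(C)C
Why: Imidazole-mediated O-silylation of the phenol, with the bulky TIPS group chosen so that the aryl silyl ether should survive the lithium amide of step 4 and the aqueous base of step 6.

Step 4
Reactants: 5 2,3,4-trimethoxy-5-[(triisopropylsilyl)oxy]benzaldehyde
Product: 6 (E)-4,4,5,5-tetramethyl-2-[2-{2,3,4-trimethoxy-5-[(triisopropylsilyl)oxy]phenyl}ethenyl]-1,3,2-dioxaborolane
Conditions: CH2(Bpin)2, lithium 2,2,6,6-tetramethylpiperidide (LiTMP), THF, 0 °C; then 5, −78 °C to rt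
Reagents that add atoms: bis[(pinacolato)boryl]methane CC1(C)OB(CB2OC(C)(C)C(C)(C)O2)OC1(C)C
Why: Boron-Wittig olefination, in which the lithiated geminal bis(boronate) adds to the aldehyde and B–O elimination gives the alkenylboronate, the E isomer being the usual outcome with aldehydes.

Step 5
Reactants: 7 2,3-dimethoxy-1,4-benzoquinone
Product: 9 5-bromo-2,3-dimethoxy-1,4-benzoquinone, via trans-5,6-dibromide 8 (not isolated)
Conditions: Br2 (1.0 equiv), AcOH, rt; then NaOAc, 60 °C
Reagents that add atoms: bromine BrBr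
Why: Addition of bromine across the unsubstituted C5=C6 bond and acetate-induced loss of HBr (addition–elimination) is the classical entry to monobromoquinones, and the dimethoxy-substituted alkene carries no hydrogen to be replaced.

Step 6
Reactants: 6 (E)-alkenylboronate; 9 5-bromo-2,3-dimethoxy-1,4-benzoquinone
Product: 10 2,3-dimethoxy-5-[(E)-2-{2,3,4-trimethoxy-5-[(triisopropylsilyl)oxy]phenyl}ethenyl]-1,4-benzoquinone
Conditions: PdCl2(dppf) (5 mol%), K3PO4, THF/H2O (10:1), degassed, 45 °C
Reagents that add atoms: none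
Why: Suzuki–Miyaura coupling, in which the bromoquinone acts as a vinylogous acyl bromide toward oxidative addition to zerovalent palladium and the alkenylboronate transfers with retention, so the E alkene should be kept while the mild phosphate base spares quinone and silyl ether.

Step 7
Reactants: 10 TIPS-protected styrylquinone
Product: 11 2-[(E)-2-(5-hydroxy-2,3,4-trimethoxyphenyl)ethenyl]-5,6-dimethoxy-1,4-benzoquinone
Conditions: Bu4NF, AcOH (1:1), THF, 0 °C to rt
Reagents that add atoms: none
Why: Fluoride-mediated cleavage of the aryl silyl ether, buffered with acetic acid so that no free phenoxide is exposed to the electrophilic quinone.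

Step 8
Reactants: 11 2-[(E)-2-(5-hydroxy-2,3,4-trimethoxyphenyl)ethenyl]-5,6-dimethoxy-1,4-benzoquinone
Product: 12 2-[(3S)-6-hydroxy-7,8-dimethoxychroman-3-yl]-5,6-dimethoxy-1,4-benzoquinone
Conditions: BINOL-derived N-triflyl imidodiphosphorimidate (IDPi) Brønsted acid, single enantiomer (10 mol%), PhCF3 (0.02 M), 5 Å MS, 50 °C, argon
Reagents that add atoms: none
Why: Proposed new method: protonation of the quinone carbonyl that is vinylogous to the styryl group makes benzylic C4 the δ-terminus of a 1,6-acceptor, a suprafacial 1,5-hydride shift from the methyl group of the C8a methoxy ether through a six-membered transition state then gives the aryloxycarbenium ion O1=C2H2(+) and a hydroxy quinone-methide dienol, and the exocyclic carbon of that dienol (C3) adds to C2 before proton loss restores the quinone, so that 11 is isomerised to 12 with no reagent consumed. The closest known reaction type is the acid-catalysed hydride-shift/cyclisation (internal redox) of ortho-alkoxyaryl alkylidene malonates to 3,3-disubstituted chromans, including chiral-acid versions; a methyl ether as hydride donor and a vinylquinone as acceptor have not been shown. The pyran ring (ring C) closes by 6-endo-trig attack of C3 on the oxocarbenium carbon C2, the C2=O1 bond lying inside the new ring. The C3 stereocentre is created in this C–C bond formation and should be controlled by the chiral counter-anion, which is paired with the oxocarbenium ion and hydrogen-bonded to the dienol hydroxyl and so leaves one face of C3 open; the catalyst antipode is chosen for 3S. The step needs site selectivity among five methoxy groups and regioselectivity at the alkene: only the C8a methoxy group lies 1,5 to C4, and only C4 is conjugated to the activated carbonyl. Reactivity of the poor methyl donor is helped by the substrate itself, because this methoxy group is flanked by the side chain and the C8 methoxy group and is therefore twisted out of the ring plane, which holds a C–H bond over the π face of C4 and frees an oxygen lone pair to stabilise the cation.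

**Compound list**

1 | 2,3,4-trimethoxybenzaldehyde | COc1ccc(C=O)c(OC)c1OC | starting material
2 | 5-bromo-2,3,4-trimethoxybenzaldehyde | COc1c(Br)cc(C=O)c(OC)c1OC | intermediate
3 | 2,3,4-trimethoxy-5-(4,4,5,5-tetramethyl-1,3,2-dioxaborolan-2-yl)benzaldehyde | COc1c(B2OC(C)(C)C(C)(C)O2)cc(C=O)c(OC)c1OC | intermediate (not isolated)
4 | 5-hydroxy-2,3,4-trimethoxybenzaldehyde | COc1c(O)cc(C=O)c(OC)c1OC | intermediate
5 | 2,3,4-trimethoxy-5-[(triisopropylsilyl)oxy]benzaldehyde | COc1c(O[Si](C(C)C)(C(C)C)C(C)C)cc(C=O)c(OC)c1OC | intermediate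
6 | (E)-4,4,5,5-tetramethyl-2-[2-{2,3,4-trimethoxy-5-[(triisopropylsilyl)oxy]phenyl}ethenyl]-1,3,2-dioxaborolane | COc1c(O[Si](C(C)C)(C(C)C)C(C)C)cc(/C=C/B2OC(C)(C)C(C)(C)O2)c(OC)c1OC | intermediate
7 | 2,3-dimethoxy-1,4-benzoquinone | COC1=C(OC)C(=O)C=CC1=O | starting material
8 | trans-5,6-dibromo-2,3-dimethoxycyclohex-2-ene-1,4-dione (racemic, one enantiomer drawn) | COC1=C(OC)C(=O)[C@H](Br)[C@@H](Br)C1=O | intermediate (not isolated)
9 | 5-bromo-2,3-dimethoxy-1,4-benzoquinone | COC1=C(OC)C(=O)C(Br)=CC1=O | intermediate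
10 | 2,3-dimethoxy-5-[(E)-2-{2,3,4-trimethoxy-5-[(triisopropylsilyl)oxy]phenyl}ethenyl]-1,4-benzoquinone | COC1=C(OC)C(=O)C(/C=C/c2cc(O[Si](C(C)C)(C(C)C)C(C)C)c(OC)c(OC)c2OC)=CC1=O | intermediate
11 | 2-[(E)-2-(5-hydroxy-2,3,4-trimethoxyphenyl)ethenyl]-5,6-dimethoxy-1,4-benzoquinone | COC1=C(OC)C(=O)C(/C=C/c2cc(O)c(OC)c(OC)c2OC)=CC1=O | intermediate
12 | 2-[(3S)-6-hydroxy-7,8-dimethoxychroman-3-yl]-5,6-dimethoxy-1,4-benzoquinone | COC1=C(OC)C(=O)C([C@H]2COc3c(cc(O)c(OC)c3OC)C2)=CC1=O | target

**Count**

Total step count: 8. Longest linear sequence: 7 steps (from 1 through steps 1, 2, 3, 4, 6, 7 and 8).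

**Steps most likely to fail**

1. Step 8. The methyl C–H bond may not deliver hydride at a temperature the catalyst and the quinone tolerate. Traces of water may intercept the oxocarbenium ion, with net loss of formaldehyde. The C–C closure may show poor facial selectivity. The product may also undergo a second hydride transfer to its own quinone.

   The fallback uses known chemistry only, sets out from 4 and 9 and returns at 12. It builds the chroman conventionally and sets C3 by asymmetric hydrogenation.
   - Ring A: BCl3 (CH2Cl2, −78 to 0 °C), chelated to the formyl group, should cleave only the methyl ether ortho to it in 4 and give 2,5-dihydroxy-3,4-dimethoxybenzaldehyde F1.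
   - Ring B: 9 is reduced with aqueous Na2S2O4 to 5-bromo-2,3-dimethoxybenzene-1,4-diol F2, benzylated (BnBr, K2CO3, DMF) to 1,4-bis(benzyloxy)-5-bromo-2,3-dimethoxybenzene F3, coupled with the Reformatsky reagent BrZnCH2CO2tBu (Pd2(dba)3, XPhos, THF) to tert-butyl 2-[2,5-bis(benzyloxy)-3,4-dimethoxyphenyl]acetate F4, and cleaved with CF3CO2H in CH2Cl2 to 2-[2,5-bis(benzyloxy)-3,4-dimethoxyphenyl]acetic acid F5.
   - Assembly: Perkin condensation of F1 with F5 (Ac2O, Et3N, 110 °C) should give 3-[2,5-bis(benzyloxy)-3,4-dimethoxyphenyl]-7,8-dimethoxy-2-oxo-2H-chromen-6-yl acetate F6. Excess i-Bu2AlH reduces lactone and acetate to (Z)-2-[2,5-bis(benzyloxy)-3,4-dimethoxyphenyl]-3-(2,5-dihydroxy-3,4-dimethoxyphenyl)prop-2-en-1-ol F7. A Mitsunobu reaction (PPh3, DIAD, THF) closes this to 3-[2,5-bis(benzyloxy)-3,4-dimethoxyphenyl]-7,8-dimethoxy-2H-chromen-6-ol F8.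
   - Stereocentre and end game: asymmetric hydrogenation with a cationic iridium complex [Ir(cod)(L)]BArF of a chiral phosphine–oxazoline ligand L (H2, CH2Cl2) gives (3S)-3-[2,5-bis(benzyloxy)-3,4-dimethoxyphenyl]-7,8-dimethoxychroman-6-ol F9. Hydrogenolysis (H2, Pd/C, EtOAc/MeOH) gives 2-[(3S)-6-hydroxy-7,8-dimethoxychroman-3-yl]-5,6-dimethoxybenzene-1,4-diol F10, and Ag2O in Et2O should oxidise only the hydroquinone ring to give 12.

2. Step 6. The quinone may consume the alkenylboronate by oxidative homocoupling, the aqueous base may degrade the bromoquinone, and palladium hydride species may reduce the quinone.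

   The fallback sets out from 9 and 6 and returns at 10; it moves the coupling to the hydroquinone oxidation level, where none of these processes can occur. Compound 9 is reduced with aqueous Na2S2O4 to 5-bromo-2,3-dimethoxybenzene-1,4-diol F2 (the compound already described in the fallback for step 8). F2 is coupled with 6 (Pd(OAc)2, SPhos, K3PO4, degassed dioxane/H2O, 60 °C) to 2,3-dimethoxy-5-[(E)-2-{2,3,4-trimethoxy-5-[(triisopropylsilyl)oxy]phenyl}ethenyl]benzene-1,4-diol F11. Ag2O (Et2O, MgSO4, rt) then oxidises the hydroquinone to 10.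

3. Step 2. Protodebromination may compete in the borylation of the electron-rich bromide, and the peroxide may attack the formyl group (Dakin-type oxidation) during the hydroxylation.

   The fallback sets out from 2 and returns at 4; it masks the aldehyde and forms the C–O bond directly. Compound 2 is converted with ethylene glycol and TsOH (toluene, Dean–Stark) into 2-(5-bromo-2,3,4-trimethoxyphenyl)-1,3-dioxolane F12. Palladium-catalysed hydroxylation (Pd2(dba)3, tBuXPhos, KOH, dioxane/H2O, 100 °C) gives 5-(1,3-dioxolan-2-yl)-2,3,4-trimethoxyphenol F13, and dilute HCl in THF releases 4.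

**Further compounds**

F1 | step 8 | 2,5-dihydroxy-3,4-dimethoxybenzaldehyde | COc1c(O)cc(C=O)c(O)c1OC
F2 | step 8 | 5-bromo-2,3-dimethoxybenzene-1,4-diol | COc1c(OC)c(O)c(Br)cc1O
F3 | step 8 | 1,4-bis(benzyloxy)-5-bromo-2,3-dimethoxybenzene | COc1c(OC)c(OCc2ccccc2)c(Br)cc1OCc1ccccc1
F4 | step 8 | tert-butyl 2-[2,5-bis(benzyloxy)-3,4-dimethoxyphenyl]acetate | COc1c(OC)c(OCc2ccccc2)c(CC(=O)OC(C)(C)C)cc1OCc1ccccc1
F5 | step 8 | 2-[2,5-bis(benzyloxy)-3,4-dimethoxyphenyl]acetic acid | COc1c(OC)c(OCc2ccccc2)c(CC(=O)O)cc1OCc1ccccc1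
F6 | step 8 | 3-[2,5-bis(benzyloxy)-3,4-dimethoxyphenyl]-7,8-dimethoxy-2-oxo-2H-chromen-6-yl acetate | CC(=O)Oc1cc2C=C(c3cc(OCc4ccccc4)c(OC)c(OC)c3OCc3ccccc3)C(=O)Oc2c(OC)c1OC
F7 | step 8 | (Z)-2-[2,5-bis(benzyloxy)-3,4-dimethoxyphenyl]-3-(2,5-dihydroxy-3,4-dimethoxyphenyl)prop-2-en-1-ol | OC/C(=C\c1cc(O)c(OC)c(OC)c1O)c1cc(OCc2ccccc2)c(OC)c(OC)c1OCc1ccccc1
F8 | step 8 | 3-[2,5-bis(benzyloxy)-3,4-dimethoxyphenyl]-7,8-dimethoxy-2H-chromen-6-ol | COc1c(O)cc2C=C(c3cc(OCc4ccccc4)c(OC)c(OC)c3OCc3ccccc3)COc2c1OC
F9 | step 8 | (3S)-3-[2,5-bis(benzyloxy)-3,4-dimethoxyphenyl]-7,8-dimethoxychroman-6-ol | COc1c(O)cc2C[C@@H](c3cc(OCc4ccccc4)c(OC)c(OC)c3OCc3ccccc3)COc2c1OC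
F10 | step 8 | 2-[(3S)-6-hydroxy-7,8-dimethoxychroman-3-yl]-5,6-dimethoxybenzene-1,4-diol | COc1c(O)cc2C[C@@H](c3cc(O)c(OC)c(OC)c3O)COc2c1OC
F11 | step 6 | 2,3-dimethoxy-5-[(E)-2-{2,3,4-trimethoxy-5-[(triisopropylsilyl)oxy]phenyl}ethenyl]benzene-1,4-diol | COc1c(OC)c(O)c(/C=C/c2cc(O[Si](C(C)C)(C(C)C)C(C)C)c(OC)c(OC)c2OC)cc1O
F12 | step 2 | 2-(5-bromo-2,3,4-trimethoxyphenyl)-1,3-dioxolane | COc1c(Br)cc(C2OCCO2)c(OC)c1OC
F13 | step 2 | 5-(1,3-dioxolan-2-yl)-2,3,4-trimethoxyphenol | COc1c(O)cc(C2OCCO2)c(OC)c1OC
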